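## Structural features

The target is a 3-arylcoumarin: benzene ring A is fused through C4a and C8a to a 2-pyranone ring, and C3 of that ring carries the 2,4-dihydroxyphenyl ring B through the single bond C3–C1'. Ring A is substituted on four adjacent carbons in a fixed order: a free hydroxyl on C5, a 3-methylbut-2-enyl (prenyl) chain on C6, a methoxy group on C7 and hydrogen on C8. There is no stereocentre and no stereogenic double bond, because the prenyl alkene ends in two methyl groups, so every problem is one of regiochemistry and chemoselectivity. The fragile parts are the prenyl alkene beside the C5 phenol (it closes to a 2,2-dimethylchroman under acid), the lactone (it opens with hydroxide or alkoxide) and the electron-rich triphenol (it oxidizes readily under base). The real difficulty is to place hydroxyl, prenyl and methoxy in the right sequence next to the ring fusion and to make the aryl-substituted pyranone without a late coupling on a polyoxygenated system. The key step uses the fact that C4a and C8a are neighbouring ring-A carbons that carry C4 and O1. They are the two carbons of an aryne, and the oxygen on C5, ortho to C4a, polarizes that aryne so that oxygen adds at C8a and carbon at C4a. The same C5 oxygen, as an allyl ether, then passes a three-carbon unit to C6, the only free ortho position.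

## Logic of the disconnections

**26 to 24 and 25.** The C2''=C3'' double bond of the side chain is cut (retro-cross-metathesis). C3'' and both methyl groups then come from 25, and the side chain of 24 is a plain allyl group. The cut is made here because the trisubstituted alkene beside the C5 hydroxyl is the most acid-sensitive element of 26; formed last, it meets no further reagent. The gain is that all protecting-group chemistry is done on a terminal alkene. The forward step must run on an unprotected triphenol and must not move the allyl double bond into conjugation with ring A.

**24 to 23.** The two aryl O–CH2 acetal bonds on ring B are cut. The acetals are needed because ring B has to pass through an enolate and a 190 °C step. Their removal is placed at the allyl stage, where dilute acid is harmless. The forward step demands only that the lactone and the terminal alkene survive warm dilute acid.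

**23 to 21.** The bond C6–C1'' is cut and the other end of the allyl unit is reconnected to O5 (retro-Claisen). In the forward sense the allyl carbon remote from oxygen ends on C6 as C1'', the central carbon becomes C2'', and the former O–CH2 carbon becomes the terminal CH2 that step 11 releases as propene. Regiochemistry is not a question, since the second ortho position of O5 is the ring-fusion carbon C4a. The demand is thermal stability of acetals and lactone near 190 °C.

**21 to 11, 14 and 15.** Four bonds of the pyranone are cut: O1–C8a and C4–C4a on the ring-A side, C3–C4 and O1–C2 on the arylacetate side. 11 is the source of aryne 16, 15 supplies C4 with its hydrogen, and 14 supplies C2, C3 and ring B. The gain is large: ring A arrives with its three oxygens differentiated and the allyl group already on O5, and no biaryl-type coupling is needed. The forward step makes three demands: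
- the first addition to unsymmetrical 16 must be regioselective, which the alkoxy group beside one aryne carbon ensures;
- the carbon nucleophile must be a full enolate (19), because fluoride is too weak a base for 14;
- 19 must not meet 16, so it is added only after 16 has been converted into 18.

**11 to 7, and 7 to 5 and 6.** In 11 the C–Si and O–S bonds are cut; the bromine of 7 marks the carbon that receives silicon by oxygen-to-carbon silyl transfer (8, 9, 10). Then the O–allyl bond of 7 is cut. This gives a symmetric bromodiol and a simple electrophile. The demands are that silyl transfer within 9 outruns attack of the aryllithium on the allyl group (low temperature) and that the statistical mono-allylation of 5 is accepted, with unreacted 5 recycled.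

**5 to 4, 2 and 1.** The C–Br bond between the two oxygens is cut. Direct bromination of 1 would not distinguish its three activated positions, so both hydroxyls become MOM ethers (2), which direct lithiation to the carbon between them (3). The demand is that lithiation prefers this position over those beside the methoxy group.

**14 to 13 and 12.** The MOM ethers and the methyl ester are cut, leading to the commercial acid 12. The forward steps are routine; the ester must be made first so that no activated acyl group sits beside a free ortho phenol.

## Other disconnections considered

**Alternative 1:** Ring B is taken apart instead of the pyranone. The bonds C1'–C2', C2'–C3', C4'–C5' and C5'–C6' are cut, leading to the coumarin-3-yl vinyl diazo ketone A2 and the silylethyl ethynyl ether A3.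
- Forward key step: irradiation of A2 would trigger a Wolff rearrangement, A3 would add across the ketene function in a [2+2] step, and warming would bring four-electron ring opening, six-electron ring closure and tautomerization to A1. A1 has a free 2'-hydroxyl and a fluoride-labile silylethyl group on the 4'-oxygen.
- In its favour: the oxygen pattern of ring B follows from connectivity and not from a directing effect, and the bond C3–C1' is never formed as such. On regiochemical certainty of the ring-forming event it is better than the chosen plan. Both protecting groups of A1 leave with fluoride, so the prenylphenol would not meet acid; on this point it is the equal of the chosen plan, which avoids acid by making the prenyl group last.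
- Against it here: ring B is the one part of the target that can be bought with both oxygens in place (12), so the benzannulation is spent where it is not needed. A2 must already contain the complete ring A with hydroxyl, prenyl and methoxy correctly placed, so the real difficulty is moved into the synthesis of A2 and not solved. Diazomethane chemistry is required. The extended coumarin chromophore, the C3=C4 bond and the prenyl alkene are all open to photochemical or ketene side reactions.
- Step economy: clearly longer, since a full ring-A synthesis would still be needed before the several steps that lead to A2.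

**Alternative 2:** The carbonyl carbon C2 is removed. Cutting C2–C3 and O1–C2 leaves the E-stilbene A5, in which ring A is a 2,6-dihydroxy-4-methoxyphenyl group, and CO2 as the one-carbon unit.
- Forward key step: with Pd(OAc)2 and Cs2CO3 under CO2, a phenoxide of ring A would bind divalent palladium; the alkenyl C3–H bond, which lies cis to ring A in the E isomer, would be cleaved by cyclopalladation through a six-membered ring; CO2 would insert into the Pd–C bond and the carboxylate would lactonize to A4.
- In its favour: the two hydroxyls of ring A are equivalent, so no regiochemical decision is needed at ring closure, which is better than the polarization-controlled aryne addition. The unused hydroxyl appears as the free C5–OH of A4. A5 should be reachable by standard olefination without aryllithium or aryne-precursor chemistry, an advantage in operational simplicity.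
- Against it here: the carboxylation is established for 2-hydroxystyrenes with a terminal CH2, whereas A5 requires cleavage of an internal, aryl-bearing alkenyl C–H bond on an electron-rich, easily oxidized dihydroxystilbene. The key step is therefore an extension of its own, a risk of the same order as that of the chosen key step (equal on this point). The second phenoxide can sequester palladium. A4 lacks the C6 carbon, so an O-allylation would have to precede the same Claisen, deprotection and metathesis endgame, one step more than after 21.
- Step economy: similar at best, with the allyl group installed separately instead of arriving with the ring-A building block.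

**Alternative 3:** Ring A is built on a preformed pyranone. The bonds C4a–C5, C5–C6, C7–C8 and C8–C8a are cut, giving the 6-diazoacetyl-3-aryl-2-pyranone A7 and the prenyl-substituted methoxy alkyne A8.
- Forward key step: photochemical Wolff rearrangement of A7 would place a ketene function in conjugation with the C5=C6 bond of the pyranone. [2+2] addition of A8 (oxygen-free alkyne carbon to the ketene carbonyl carbon), ring opening and six-electron closure onto pyranone C5 would give A6 after tautomerization. C5–OH comes from the ketene carbonyl, with prenyl on C6, methoxy on C7 and hydrogen on C8.
- In its favour: the complete substitution pattern of ring A is fixed by connectivity in one operation, the prenyl group arrives intact, and one fluoride desilylation would finish the synthesis. On regiocontrol and on the number of steps after the key step (one against three) it is better than the chosen plan.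
- Against it here: both components are demanding. A7 needs diazomethane acylation at the end of a multi-step pyranone synthesis. A8 is an acid- and heat-sensitive ynol ether that must be made with the prenyl chain attached. The 2-pyranone is itself photoactive, the ketene functions can add to the prenyl double bond, and the final closure has to use an oxygen-substituted, cross-conjugated alkene.
- Comparison: the gain at the end would be consumed by the two bespoke fragments. The chosen route rests on one uncertain bond-forming event that has a classical two-step substitute, whereas no simple substitute exists here if the benzannulation fails.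

Key step: step 8

Remark on the chemistry: 1, 6, 12, 15 and 25 are taken as commercial; the target has no stereogenic element, so no configuration has to be set or protected.

## Route

Step 1
Reactants: 1 5-methoxybenzene-1,3-diol (5-methoxyresorcinol)
Product: 2 1-methoxy-3,5-bis(methoxymethoxy)benzene
Conditions: MOMCl, iPr2NEt, CH2Cl2, 0 °C to rt
Reagents that add atoms: chloromethyl methyl ether, COCCl
Why: Base-mediated O-alkylation of both phenols with the reactive α-chloro ether; the two MOM ethers are installed as the directing groups for step 2.

Step 2
Reactants: 2 1-methoxy-3,5-bis(methoxymethoxy)benzene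
Product: 4 2-bromo-5-methoxy-1,3-bis(methoxymethoxy)benzene, via aryllithium 3 (not isolated)
Conditions: n-BuLi, THF, 0 °C; then BrCCl2CCl2Br, −78 °C to rt
Reagents that add atoms: 1,2-dibromo-1,1,2,2-tetrachloroethane, BrC(Cl)(Cl)C(Cl)(Cl)Br
Why: Directed ortho-metalation: the carbon between the two MOM ethers is doubly chelated and the most acidic, and aryllithium 3 takes bromine from the halogen donor, which fragments to tetrachloroethene and LiBr.

Step 3
Reactants: 4 2-bromo-5-methoxy-1,3-bis(methoxymethoxy)benzene
Product: 5 2-bromo-5-methoxybenzene-1,3-diol
Conditions: HCl (3 M aq.), MeOH, 50 °C
Reagents that add atoms: none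
Why: Acid-catalysed methanolysis of both MOM acetals (the methoxymethyl groups leave as dimethoxymethane); the aryl bromide and the methyl ether are inert.

Step 4
Reactants: 5 2-bromo-5-methoxybenzene-1,3-diol; 6 allyl bromide
Product: 7 3-(allyloxy)-2-bromo-5-methoxyphenol
Conditions: 6 (0.95 equiv), K2CO3 (1.0 equiv), acetone, rt
Reagents that add atoms: none
Why: Williamson etherification of a symmetric diol with slightly less than one equivalent of electrophile; mono-ether 7 is separated from bis-ether and unreacted 5, which is recycled, so the statistical nature of the step costs throughput but not certainty.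

Step 5
Reactants: 7 3-(allyloxy)-2-bromo-5-methoxyphenol
Product: 11 3-(allyloxy)-5-methoxy-2-(trimethylsilyl)phenyl trifluoromethanesulfonate, via aryl trimethylsilyl ether 8 (not isolated), via aryllithium 9 (not isolated), via lithium phenoxide 10 (not isolated)
Conditions: (Me3Si)2NH, THF, 70 °C, then evaporation; n-BuLi, THF, −78 °C; Tf2O, −78 to 0 °C
Reagents that add atoms: hexamethyldisilazane, C[Si](C)(C)N[Si](C)(C)C; trifluoromethanesulfonic anhydride, O=S(=O)(OS(=O)(=O)C(F)(F)F)C(F)(F)F
Why: Standard sequence to an ortho-silylaryl triflate: O-silylation, bromine–lithium exchange and anionic 1,3 oxygen-to-carbon silyl shift (retro-Brook) put silicon on the carbon marked by bromine, and phenoxide 10 is trapped as the triflate. The silyl shift is fast at −78 °C, where aryllithium 9 does not yet add to the allyl double bond.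

Step 6
Reactants: 12 2-(2,4-dihydroxyphenyl)acetic acid
Product: 13 methyl 2-(2,4-dihydroxyphenyl)acetate
Conditions: MeOH, H2SO4 (cat.), reflux
Reagents that add atoms: methanol, CO
Why: Fischer esterification; any benzofuranone formed from the ortho-hydroxy acid is reopened by methanol under the same conditions.

Step 7
Reactants: 13 methyl 2-(2,4-dihydroxyphenyl)acetate
Product: 14 methyl 2-[2,4-bis(methoxymethoxy)phenyl]acetate
Conditions: MOMCl, iPr2NEt, CH2Cl2, 0 °C to rt
Reagents that add atoms: chloromethyl methyl ether, COCCl
Why: O-alkylation of both phenols; MOM ethers withstand the enolate, the fluoride and the 190 °C of steps 8 and 9 and leave under mild acid in step 10.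

Step 8
Reactants: 11 3-(allyloxy)-5-methoxy-2-(trimethylsilyl)phenyl trifluoromethanesulfonate; 14 methyl 2-[2,4-bis(methoxymethoxy)phenyl]acetate; 15 N,N-dimethylformamide
Product: 21 5-(allyloxy)-7-methoxy-3-[2,4-bis(methoxymethoxy)phenyl]coumarin, via aryne 16 (not isolated), via benzoxete 17 (not isolated), via ortho-quinone methide 18 (not isolated), via lithium enolate 19 (not isolated), via aminolactone 20 (not isolated)
Conditions: 11, CsF (3 equiv), dry DMF (15 as solvent), rt until 11 is consumed; then enolate from 14 and LiN(SiMe3)2 (THF, −78 °C) added at −40 °C, warmed to 60 °C; H2O work-up
Reagents that add atoms: none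
Why: Proposed new method: the one-pot union of an aryne, DMF and a carbon acid to a coumarin is established for 1,3-dicarbonyl compounds; the extension proposed here uses the preformed lithium enolate 19 of a simple arylacetate, added only after the aryne has been consumed, because CsF cannot be expected to enolize 14 and a free ester enolate present during aryne release would be arylated directly. CsF removes the trimethylsilyl group of 11 and triflate leaves to give 16; the carbonyl oxygen of 15 adds to the aryne carbon remote from the allyloxy group (the future C8a), the aryl anion that develops beside the inductively stabilizing alkoxy group closes on the iminium carbon (4-exo-trig) to benzoxete 17, and four-electron ring opening gives 18, a push–pull ortho-quinone methide that behaves as a masked salicylaldehyde iminium ion and should persist in dry DMF. Enolate 19 adds to the exocyclic carbon of 18 in a Mannich-type step that forms C3–C4 and restores the aromatic ring, the phenoxide so released attacks the methyl ester in a 6-exo-trig acyl substitution that forms O1–C2 and closes the pyranone ring as aminolactone 20, and E1cB loss of dimethylamine across C3–C4 on warming gives 21. The closest known reactions are the aryne/DMF coumarin synthesis with malonates or β-keto esters, the hydrolysis of the same aryne–DMF adducts to salicylaldehydes, and the Mannich addition of lithium ester enolates to iminium ions. No stereocentre is created in 21, since the two sp3 centres of 20 are erased by the elimination. The selectivity required is the regiochemistry of the first addition to unsymmetrical 16; the alkoxy group next to one aryne carbon secures it by making the distal carbon the site of attack, and the methoxy group, two positions further away, is too remote to compete. Ring closure before elimination ensures that ring A and the carbonyl group are cis on the new C3=C4 bond, as the lactone requires.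

Step 9
Reactants: 21 5-(allyloxy)-7-methoxy-3-[2,4-bis(methoxymethoxy)phenyl]coumarin
Product: 23 6-allyl-5-hydroxy-7-methoxy-3-[2,4-bis(methoxymethoxy)phenyl]coumarin, via dienone 22 (not isolated)
Conditions: PhNEt2, 190 °C, sealed tube, argon
Reagents that add atoms: none
Why: Aromatic Claisen rearrangement: a concerted [3,3] shift moves the allyl terminus to C6, the only unsubstituted ortho position (the other is the ring-fusion carbon C4a), and dienone 22 tautomerizes to the phenol. The weakly basic aniline solvent keeps the MOM acetals and the lactone intact.

Step 10
Reactants: 23 6-allyl-5-hydroxy-7-methoxy-3-[2,4-bis(methoxymethoxy)phenyl]coumarin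
Product: 24 6-allyl-3-(2,4-dihydroxyphenyl)-5-hydroxy-7-methoxycoumarin
Conditions: HCl (3 M aq.), MeOH/THF, 50 °C
Reagents that add atoms: none
Why: Acid-catalysed acetal cleavage of both MOM groups; it is placed before the prenyl group exists because a monosubstituted allyl group does not undergo the acid-promoted ring closure onto the C5 phenol that threatens an ortho-prenylphenol.

Step 11
Reactants: 24 6-allyl-3-(2,4-dihydroxyphenyl)-5-hydroxy-7-methoxycoumarin; 25 2-methylbut-2-ene
Product: 26 3-(2,4-dihydroxyphenyl)-5-hydroxy-7-methoxy-6-(3-methylbut-2-enyl)coumarin (target)
Conditions: second-generation Grubbs catalyst RuCl2(=CHPh)(PCy3)(H2IMes) (5 mol %), 25 (large excess), CH2Cl2, 40 °C, sealed tube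
Reagents that add atoms: none
Why: Olefin cross-metathesis: the terminal alkene exchanges its CH2 end for the isopropylidene unit of 25, propene leaves, and the trisubstituted product is too hindered to re-enter the cycle. The catalyst tolerates free phenols, and no stereocentre or stereogenic alkene is formed.

## Compound list

1 | 5-methoxybenzene-1,3-diol (5-methoxyresorcinol) | COc1cc(O)cc(O)c1 | starting material
2 | 1-methoxy-3,5-bis(methoxymethoxy)benzene | COCOc1cc(OC)cc(OCOC)c1 | intermediate
3 | [4-methoxy-2,6-bis(methoxymethoxy)phenyl]lithium | [Li]c1c(OCOC)cc(OC)cc1OCOC | intermediate
4 | 2-bromo-5-methoxy-1,3-bis(methoxymethoxy)benzene | COCOc1cc(OC)cc(OCOC)c1Br | intermediate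
5 | 2-bromo-5-methoxybenzene-1,3-diol | COc1cc(O)c(Br)c(O)c1 | intermediate
6 | allyl bromide (3-bromoprop-1-ene) | C=CCBr | starting material
7 | 3-(allyloxy)-2-bromo-5-methoxyphenol | COc1cc(O)c(Br)c(OCC=C)c1 | intermediate
8 | [3-(allyloxy)-2-bromo-5-methoxyphenoxy]trimethylsilane | COc1cc(OCC=C)c(Br)c(O[Si](C)(C)C)c1 | intermediate
9 | [2-(allyloxy)-4-methoxy-6-(trimethylsilyloxy)phenyl]lithium | [Li]c1c(OCC=C)cc(OC)cc1O[Si](C)(C)C | intermediate
10 | lithium 3-(allyloxy)-5-methoxy-2-(trimethylsilyl)phenoxide | [Li]Oc1cc(OC)cc(OCC=C)c1[Si](C)(C)C | intermediate
11 | 3-(allyloxy)-5-methoxy-2-(trimethylsilyl)phenyl trifluoromethanesulfonate | COc1cc(OCC=C)c([Si](C)(C)C)c(OS(=O)(=O)C(F)(F)F)c1 | intermediate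
12 | 2-(2,4-dihydroxyphenyl)acetic acid | OC(=O)Cc1ccc(O)cc1O | starting material
13 | methyl 2-(2,4-dihydroxyphenyl)acetate | COC(=O)Cc1ccc(O)cc1O | intermediate
14 | methyl 2-[2,4-bis(methoxymethoxy)phenyl]acetate | COCOc1ccc(CC(=O)OC)c(OCOC)c1 | intermediate
15 | N,N-dimethylformamide | CN(C)C=O | starting material
16 | 3-(allyloxy)-5-methoxybenzyne (1-(allyloxy)-5-methoxycyclohexa-1,3-dien-5-yne ring written as a Kekulé form) | COC1=CC#CC(OCC=C)=C1 | intermediate
17 | 3-(allyloxy)-5-methoxy-N,N-dimethyl-2H-benzo[b]oxet-2-amine | CN(C)C1Oc2cc(OC)cc(OCC=C)c12 | intermediate
18 | 3-(allyloxy)-2-[(dimethylamino)methylidene]-5-methoxycyclohexa-3,5-dien-1-one | O=C1C=C(OC)C=C(OCC=C)C1=CN(C)C | intermediate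
19 | lithium enolate of 14 (lithium 2-[2,4-bis(methoxymethoxy)phenyl]-1-methoxyethen-1-olate) | [Li]OC(OC)=Cc1ccc(OCOC)cc1OCOC | intermediate
20 | 5-(allyloxy)-4-(dimethylamino)-7-methoxy-3-[2,4-bis(methoxymethoxy)phenyl]chroman-2-one (mixture of diastereomers) | COCOc1ccc(C2C(N(C)C)c3c(OCC=C)cc(OC)cc3OC2=O)c(OCOC)c1 | intermediate
21 | 5-(allyloxy)-7-methoxy-3-[2,4-bis(methoxymethoxy)phenyl]coumarin | COCOc1ccc(-c2cc3c(OCC=C)cc(OC)cc3oc2=O)c(OCOC)c1 | intermediate
22 | 6-allyl-7-methoxy-3-[2,4-bis(methoxymethoxy)phenyl]-2H-chromene-2,5(6H)-dione (racemic) | COCOc1ccc(C2=CC3=C(C=C(OC)C(CC=C)C3=O)OC2=O)c(OCOC)c1 | intermediate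
23 | 6-allyl-5-hydroxy-7-methoxy-3-[2,4-bis(methoxymethoxy)phenyl]coumarin | COCOc1ccc(-c2cc3c(O)c(CC=C)c(OC)cc3oc2=O)c(OCOC)c1 | intermediate
24 | 6-allyl-3-(2,4-dihydroxyphenyl)-5-hydroxy-7-methoxycoumarin | COc1cc2oc(=O)c(-c3ccc(O)cc3O)cc2c(O)c1CC=C | intermediate
25 | 2-methylbut-2-ene | CC=C(C)C | starting material
26 | 3-(2,4-dihydroxyphenyl)-5-hydroxy-7-methoxy-6-(3-methylbut-2-enyl)coumarin | COc1cc2oc(=O)c(-c3ccc(O)cc3O)cc2c(O)c1CC=C(C)C | target

## Step count and least certain steps

Total step count: 11. Longest linear sequence: 9 (steps 1, 2, 3, 4, 5, 8, 9, 10, 11).

**Step 8 (key step).** Most likely failure: decay of the aryne–DMF adduct before the enolate arrives. Adduct 18 can capture a second aryne or oligomerize while it accumulates. The Mannich adduct may also stop before amine elimination and lactonization are complete, and any unconsumed 11 would be arylated by the enolate. Fallback by known chemistry, setting out from 11 and 14 and returning at 21: 11 is treated with CsF in DMF and the adduct is hydrolysed on aqueous work-up to 2-(allyloxy)-6-hydroxy-4-methoxybenzaldehyde F1. Ester 14 is saponified (LiOH, THF/H2O) to 2-[2,4-bis(methoxymethoxy)phenyl]acetic acid F2. F1 and F2 are then condensed under Perkin–Oglialoro conditions (Ac2O, Et3N, 110 °C), in which O-acylation of the phenol and intramolecular aldol condensation give 21.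

**Step 5.** Most likely failure: loss of the aryllithium to intramolecular carbolithiation of the allyl ether (five-membered ring closure) if the mixture warms before the silyl shift is complete. Protodesilylation of the very electron-rich aryl silane during an acidic work-up is a second risk. Fallback, setting out from 5 and returning at 11, so that no allyl group is present during the lithiation: 5 is bis-silylated with (Me3Si)2NH to 2-bromo-5-methoxy-1,3-bis(trimethylsilyloxy)benzene F3. Bromine–lithium exchange with retro-Brook shift desymmetrizes the molecule, and triflation of the phenoxide with loss of the remaining O-silyl group on neutral aqueous work-up gives 3-hydroxy-5-methoxy-2-(trimethylsilyl)phenyl trifluoromethanesulfonate F4. Mitsunobu etherification with allyl alcohol (PPh3, diisopropyl azodicarboxylate, THF, 0 °C) then gives 11 without a strongly basic phenoxide stage. This detour also removes the statistical allylation of step 4.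

**Step 2.** Most likely failure: incomplete regiocontrol in the metalation. Lithiation beside the methoxy group (between OMe and one MOM ether) competes with lithiation between the two MOM ethers and leads to an isomeric bromide. Fallback, setting out from 1 and returning at 11: direct electrophilic iodination of 1 with I2 and NaHCO3 in water at 0 °C is expected to go between the two hydroxyls, as it does for resorcinol itself, giving 2-iodo-5-methoxybenzene-1,3-diol F5. Mono-allylation as in step 4 gives 3-(allyloxy)-2-iodo-5-methoxyphenol F6, and the conditions of step 5 (iodine–lithium exchange in place of bromine–lithium exchange) give 11.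

**Step 11.** Most likely failure: migration of the allyl double bond into conjugation with ring A by ruthenium hydride species, followed by metathesis of the shifted alkene with loss of one carbon. Slow turnover from poor solubility or catalyst binding of the free triphenol is a second risk. Fallback, setting out from 24 and returning at 26: peracetylation (Ac2O, pyridine) gives 6-allyl-3-(2,4-diacetoxyphenyl)-7-methoxy-2-oxo-2H-chromen-5-yl acetate F7. Cross-metathesis with 25 under the same catalyst gives 3-(2,4-diacetoxyphenyl)-7-methoxy-6-(3-methylbut-2-enyl)-2-oxo-2H-chromen-5-yl acetate F8. Brief methanolysis of the three aryl acetates (K2CO3, MeOH, 0 °C, then neutralization) releases 26 without any acid contact.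

## Further compounds

F1 | step 8 | 2-(allyloxy)-6-hydroxy-4-methoxybenzaldehyde | COc1cc(O)c(C=O)c(OCC=C)c1
F2 | step 8 | 2-[2,4-bis(methoxymethoxy)phenyl]acetic acid | COCOc1ccc(CC(=O)O)c(OCOC)c1
F3 | step 5 | 2-bromo-5-methoxy-1,3-bis(trimethylsilyloxy)benzene | COc1cc(O[Si](C)(C)C)c(Br)c(O[Si](C)(C)C)c1
F4 | step 5 | 3-hydroxy-5-methoxy-2-(trimethylsilyl)phenyl trifluoromethanesulfonate | COc1cc(O)c([Si](C)(C)C)c(OS(=O)(=O)C(F)(F)F)c1
F5 | step 2 | 2-iodo-5-methoxybenzene-1,3-diol | COc1cc(O)c(I)c(O)c1
F6 | step 2 | 3-(allyloxy)-2-iodo-5-methoxyphenol | COc1cc(O)c(I)c(OCC=C)c1
F7 | step 11 | 6-allyl-3-(2,4-diacetoxyphenyl)-7-methoxy-2-oxo-2H-chromen-5-yl acetate | COc1cc2oc(=O)c(-c3ccc(OC(C)=O)cc3OC(C)=O)cc2c(OC(C)=O)c1CC=C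
F8 | step 11 | 3-(2,4-diacetoxyphenyl)-7-methoxy-6-(3-methylbut-2-enyl)-2-oxo-2H-chromen-5-yl acetate | COc1cc2oc(=O)c(-c3ccc(OC(C)=O)cc3OC(C)=O)cc2c(OC(C)=O)c1CC=C(C)C
A1 | alternative 1 | 3-[2-hydroxy-4-[2-(trimethylsilyl)ethoxy]phenyl]-7-methoxy-6-(3-methylbut-2-enyl)-5-(triisopropylsilyloxy)coumarin | COc1cc2oc(=O)c(-c3ccc(OCC[Si](C)(C)C)cc3O)cc2c(O[Si](C(C)C)(C(C)C)C(C)C)c1CC=C(C)C
A2 | alternative 1 | (E)-1-diazo-4-[7-methoxy-6-(3-methylbut-2-enyl)-2-oxo-5-(triisopropylsilyloxy)-2H-chromen-3-yl]but-3-en-2-one | COc1cc2oc(=O)c(/C=C/C(=O)C=[N+]=[N-])cc2c(O[Si](C(C)C)(C(C)C)C(C)C)c1CC=C(C)C
A3 | alternative 1 | [2-(ethynyloxy)ethyl]trimethylsilane | C#COCC[Si](C)(C)C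
A4 | alternative 2 | 5-hydroxy-7-methoxy-3-[2,4-bis(methoxymethoxy)phenyl]coumarin | COCOc1ccc(-c2cc3c(O)cc(OC)cc3oc2=O)c(OCOC)c1
A5 | alternative 2 | (E)-2-[2-[2,4-bis(methoxymethoxy)phenyl]ethenyl]-5-methoxybenzene-1,3-diol | COCOc1ccc(/C=C/c2c(O)cc(OC)cc2O)c(OCOC)c1
A6 | alternative 3 | 5-hydroxy-7-methoxy-6-(3-methylbut-2-enyl)-3-[2,4-bis(triisopropylsilyloxy)phenyl]coumarin | COc1cc2oc(=O)c(-c3ccc(O[Si](C(C)C)(C(C)C)C(C)C)cc3O[Si](C(C)C)(C(C)C)C(C)C)cc2c(O)c1CC=C(C)C
A7 | alternative 3 | 6-(2-diazoacetyl)-3-[2,4-bis(triisopropylsilyloxy)phenyl]-2H-pyran-2-one | O=C(C=[N+]=[N-])c1ccc(-c2ccc(O[Si](C(C)C)(C(C)C)C(C)C)cc2O[Si](C(C)C)(C(C)C)C(C)C)c(=O)o1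
A8 | alternative 3 | 1-methoxy-5-methylhex-4-en-1-yne | COC#CCC=C(C)C
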